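(The numbers in the tables are calculated with constants of no real substance; noise was put on by code.)

- A small charge of free catalyst, 5.0 mM against 0.10 M of substrate, worked for 40 min in elm, ash and oak, which differ in [scavenger] and nothing else.

| setting | summer | dusk | elm | ash | oak |
|---|---|---|---|---|---|
| substrate | 0.10 M | 0.10 M | 0.10 M | 0.10 M | 0.10 M |
| partner | 0.20 M | 0.20 M | 0.200 M | 0.200 M | 0.200 M |
| scavenger | 0.14 M | 0.41 M | 0.120 M | 0.180 M | 0.270 M |
| free catalyst | 5 mM | 5 mM | 5.0 mM | 5.0 mM | 5.0 mM |
| remark | run made earlier | run made earlier |  |  |  |
| time |  |  | 40 min | 40 min | 40 min |

- summer (time / min: substrate / %, target / %): 8.00: 77, 23; 15.0: 55, 42; 20.0: 44, 50; 30.0: 33, 66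
- dusk (time / min: substrate / %, target / %): 2.50: 91, 11; 5.00: 86, 13; 12.0: 63, 36; 30.0: 31, 67

(each reading ± 2 percentage points)

- what is said of target includes idle complex
- what is said of released group includes idle adduct
- the earlier runs were read with a standard deviation of 2 percentage points
- steps that have been proposed: free catalyst + target <-> idle complex; partner + released group <-> idle adduct; catalyst intermediate C -> free catalyst + target; substrate + free catalyst <-> catalyst intermediate A; partner + catalyst intermediate A <-> catalyst intermediate B; scavenger + released group -> scavenged by-product; catalyst intermediate B -> released group + catalyst intermediate C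

- part of the substrate that has reacted at the end, elm
- part of the substrate that has reacted at the end, ash
- part of the substrate that has reacted at the end, oak
- what raising the concentration of scavenger from its lowest to its highest value here does to the part of the substrate that has reacted (changes below 5 percentage points count as none) (it rises / it falls / no change)

- I began with the last readings, at 30.0 min: substrate stood at 33 % in summer and 31 % in dusk, with [scavenger] at 0.14 M and 0.41 M. They lay 2 percentage points apart and a reading scatters by 2 points, so at these charges of substrate, partner and free catalyst I could read no effect of scavenger and took one curve.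
- I replaced that curve by its mean, a pseudo-first-order constant of 0.0380 min⁻¹, and multiplied it by the time, which gave 1.52, the number of mean lifetimes of substrate that fit into the flask's time, which I called D.
- The share unreacted is then exp(−D), so I expected 78.1 % reacted in each of the three flasks.
- To test whether one number was enough, I held the mean curve against readings it was not made from: in summer at 15.0 min it missed by 1.6 points and in dusk at 12.0 min by 0.38 points, but in dusk at 5.00 min it lay 3.3 points below the reading, against a scatter of 2 points. The last 10.0 min remained an extrapolation.
- The forecast gave 76 % for elm, 77 % for ash and 78 % for oak, the first two below my figure, and no change, saying of scavenger: “That effect looks small.”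
- The flasks gave 77.7 % for elm, 77.8 % for ash and 77.8 % for oak, a change of 0.17 points across the scavenger range, which is no change.

    free catalyst + target ⇌ idle complex (K = 9.60 L mol⁻¹, k = 1.70 L mol⁻¹ min⁻¹)
    partner + released group ⇌ idle adduct, settled at all times (K = 15.0 L mol⁻¹)
    catalyst intermediate C → free catalyst + target (k = 4.50 min⁻¹)
    substrate + free catalyst ⇌ catalyst intermediate A (K = 29.0 L mol⁻¹, k = 29.0 L mol⁻¹ min⁻¹)
    partner + catalyst intermediate A ⇌ catalyst intermediate B (K = 14.0 L mol⁻¹, k = 12.0 L mol⁻¹ min⁻¹)
    scavenger + released group → scavenged by-product (k = 23.0 L mol⁻¹ min⁻¹)
    catalyst intermediate B → released group + catalyst intermediate C (k = 4.50 min⁻¹)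

- At the end, free scavenger stood at 38.1 % of its charge in elm and 71.7 % in oak, while free partner stood at 60.7 % and 61.3 % of its own. Oak's result, put back as −ln of the unreacted share, gives 1.51 against D of 1.52. Scaled to oak read at 10 min, D gives 31.6 % reacted, and that flask stood at 31.5 %.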